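In the elm run the intermediate climbs to 14.2 % within 0.333 min, yet losing 13 percentage points from its highest reading takes 3.17 min.

| setting | elm | flask |
|---|---|---|
| substrate | 0.36 M | 0.36 M |
| remark | the very flask that is asked about, followed so far |  |
| time |  | 20 min |

- elm (time / min: intermediate / %, target / %): 0.167: 9.4, 0.8; 0.333: 14.2, 3.2; 0.833: 16.3, 10.8; 2.00: 7.5, 20.9; 4.00: 3.5, 24.5; 10.0: 0, 29.3

(standard deviation of a reading: 1 percentage point)

- time, not beyond 20 min, at which the flask holds most intermediate
- the amount of intermediate, in percent of the substrate charged, at that time
- earliest time at which at least nineteen twentieths of that best amount are there, in min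
- latest time at which they still are, in min



Taking two first-order steps as a working reckoning, the fall of the intermediate between 0.833 min and 2.00 min reads as a slow rate, 0.665 min⁻¹. Drawn back to the start, this tail meets 28.4 % of the charge. Lying below the whole charge, it puts the slow rate on the making of intermediate and the fast rate on its loss. The intercept equals the slow rate over the difference of the rates, so the fast rate is 3.01 min⁻¹.

Two limits bracket the flask. With its loss balancing its making at once (the quasi-steady state), the intermediate stands at 22.1 % of the substrate left and falls from time zero. With its loss stopped, it piles up. The two-step curve rises until it meets that balance line and turns there, at the crossing time, ln(fast/slow) over the difference of the rates: 0.644 min, far short of 20 min.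

The forecast, reasoning differently, gives 16.9 % at 0.56 min, with the window from 0.41 min to 0.82 min: “an early maximum, well inside 20 min and between readings”.

The flask peaks at 0.622 min with 16.7 %, and its window runs from 0.434 min to 0.865 min.

    substrate → intermediate (k = 0.0130 s⁻¹)
    intermediate → target (k = 0.0240 s⁻¹)
    target → over-reaction product (k = 2.50 × 10⁻⁵ s⁻¹)
    intermediate → side product (k = 0.0240 s⁻¹)
    target ⇌ isomer of the product (K = 0.760, k = 0.0430 s⁻¹)

The substrate's half-life, 0.889 min, is longer than the intermediate's half-life by its two losses together, 0.241 min. At 0.622 min the flask holds 61.6 % substrate beside 16.7 % intermediate. The neighbour flask read at 50 min, far beyond the crossing time, holds 0 % intermediate.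

The readings stem from a simulated flask for substances that don't exist, and the scatter is random.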